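**Strategy.** The decalin is cut through C5–C10 and C3–C4: ring A carries the C4 carboxyl next to quaternary C5 and an oxygen at C1, which maps onto an (E)-3-methyl-2-enoate (C4=C5) and a 2-silyloxydiene (C10=C1–C2=C3) joined by the tether C6–C9. One thermal intramolecular Diels–Alder reaction closes rings A and B and sets C4, C5 and C10, steered by the single stereocentre C7. The precursor is an acyclic triene with a C8 dioxolane, a C13 silyl ether and, as an improvement for a base-free endgame, a tert-butyl ester at C15. C7 comes from a deconjugative Evans alkylation; after cyclisation C1 is reduced, C9=C10 is introduced, and the side chain, enal and acid are unveiled.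

Key step: step 13

Remark: the target is taken as (1R,4S,5R,7S) with a (2E,4S)-acyl group; names use eremophilane numbering (C1–C10 decalin, C11–C13 on C7 with C12 = CH2, C14 = methyl on C5, C15 = carboxyl carbon on C4), β being the face of C14; TBDPS = tert-butyldiphenylsilyl, TBS = tert-butyldimethylsilyl.
Remark: compounds 1, 2, 6, 13, 18, 28 and 33 are assumed to be purchasable.

Step 1
Reactants: 1 hydroxyacetone; 2 tert-butyl (triphenylphosphoranylidene)acetate
Product: 3 tert-butyl (E)-4-hydroxy-3-methylbut-2-enoate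
Conditions: MeCN, 80 °C
Reagents that add atoms: none
Why: Wittig olefination with a stabilised ylide should give mainly the (E)-enoate (CH2OH trans to the ester); the minor (Z)-isomer tends to lactonise to the butenolide and is removed on silica.

Step 2
Reactants: 3 tert-butyl (E)-4-hydroxy-3-methylbut-2-enoate
Product: 4 tert-butyl (E)-4-[(tert-butyldiphenylsilyl)oxy]-3-methylbut-2-enoate
Conditions: t-BuPh2SiCl, imidazole, CH2Cl2, 0 °C → rt
Reagents that add atoms: tert-butyl(chloro)diphenylsilane, CC(C)(C)[Si](Cl)(c1ccccc1)c1ccccc1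
Why: Silylation of a primary alcohol through the N-silylimidazolium species; the TBDPS ether is chosen because it withstands the acid of step 3.

Step 3
Reactants: 4 tert-butyl (E)-4-[(tert-butyldiphenylsilyl)oxy]-3-methylbut-2-enoate
Product: 5 (E)-4-[(tert-butyldiphenylsilyl)oxy]-3-methylbut-2-enoic acid
Conditions: CF3CO2H/CH2Cl2 (1:4), 0 °C → rt
Reagents that add atoms: none
Why: Acidolysis of the tert-butyl ester by alkyl–oxygen cleavage (loss of 2-methylpropene) leaves the acid-stable silyl ether and the alkene geometry untouched.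

Step 4
Reactants: 5 (E)-4-[(tert-butyldiphenylsilyl)oxy]-3-methylbut-2-enoic acid; 6 (S)-4-benzyl-1,3-oxazolidin-2-one
Product: 8 (S)-4-benzyl-3-{(E)-4-[(tert-butyldiphenylsilyl)oxy]-3-methylbut-2-enoyl}-1,3-oxazolidin-2-one, via mixed pivalic anhydride 7 (not isolated)
Conditions: t-BuCOCl, Et3N, THF, −20 °C; then 6, LiCl, rt
Reagents that add atoms: pivaloyl chloride, CC(C)(C)C(Cl)=O (its acyl group is found in 7 only, not in 8)
Why: N-Acylation of the oxazolidinone by the mixed-anhydride method, the nucleophile attacking the less hindered enoyl carbonyl of 7.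

Step 5
Reactants: 3 tert-butyl (E)-4-hydroxy-3-methylbut-2-enoate
Product: 9 tert-butyl (E)-4-bromo-3-methylbut-2-enoate
Conditions: CBr4, PPh3, CH2Cl2, 0 °C
Reagents that add atoms: tetrabromomethane, BrC(Br)(Br)Br
Why: Appel reaction (SN2 displacement of the alkoxyphosphonium ion by bromide) under neutral conditions keeps the (E)-geometry.

Step 6
Reactants: 8 (S)-4-benzyl-3-{(E)-4-[(tert-butyldiphenylsilyl)oxy]-3-methylbut-2-enoyl}-1,3-oxazolidin-2-one; 9 tert-butyl (E)-4-bromo-3-methylbut-2-enoate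
Product: 11 tert-butyl (2E,5S)-5-{[(4S)-4-benzyl-2-oxo-1,3-oxazolidin-3-yl]carbonyl}-6-{[(tert-butyldiphenylsilyl)oxy]methyl}-3-methylhepta-2,6-dienoate, via sodium Z-dienolate 10 (not isolated)
Conditions: NaN(SiMe3)2, THF, −78 °C; then 9, −78 → −40 °C
Reagents that add atoms: sodium hexamethyldisilazide, C[Si](C)(C)[N-][Si](C)(C)C.[Na+] (sodium is found in 10 only)
Why: Deconjugative Evans alkylation: the base removes a proton from the methyl group cis to the carbonyl, and the chelated (Z)-dienolate 10 is alkylated at its α-carbon (SN2 on the allylic bromide) on the face away from the benzyl group, which sets C7 as S and places the alkene at C11=C12.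

Step 7
Reactants: 11 tert-butyl (2E,5S)-5-{[(4S)-4-benzyl-2-oxo-1,3-oxazolidin-3-yl]carbonyl}-6-{[(tert-butyldiphenylsilyl)oxy]methyl}-3-methylhepta-2,6-dienoate
Product: 12 tert-butyl (2E,5S)-6-{[(tert-butyldiphenylsilyl)oxy]methyl}-5-[(ethylsulfanyl)carbonyl]-3-methylhepta-2,6-dienoate
Conditions: EtSH, n-BuLi, THF, 0 °C
Reagents that add atoms: ethanethiol, CCS
Why: Acyl transfer to a soft, weakly basic thiolate at the exocyclic carbonyl removes the auxiliary (recovered) without epimerising C7 and leaves the hindered tert-butyl enoate alone.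

Step 8
Reactants: 12 tert-butyl (2E,5S)-6-{[(tert-butyldiphenylsilyl)oxy]methyl}-5-[(ethylsulfanyl)carbonyl]-3-methylhepta-2,6-dienoate; 13 ethyl 3-iodopropanoate
Product: 15 1-tert-butyl 9-ethyl (2E,5S)-5-{3-[(tert-butyldiphenylsilyl)oxy]prop-1-en-2-yl}-3-methyl-6-oxonon-2-enedioate, via organozinc iodide 14 (not isolated)
Conditions: Zn dust (activated with Me3SiCl and BrCH2CH2Br), THF, 35 °C; then 12, PdCl2(PPh3)2 (5 mol %), toluene, rt
Reagents that add atoms: zinc, [Zn] (found in 14 only)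
Why: Fukuyama coupling: zerovalent palladium inserts into the C–S bond, the alkylzinc transmetalates and reductive elimination gives the C8 ketone under neutral conditions that spare both esters and the C7 stereocentre.

Step 9
Reactants: 15 1-tert-butyl 9-ethyl (2E,5S)-5-{3-[(tert-butyldiphenylsilyl)oxy]prop-1-en-2-yl}-3-methyl-6-oxonon-2-enedioate
Product: 16 1-tert-butyl 9-ethyl (2E,5S)-5-{3-[(tert-butyldiphenylsilyl)oxy]prop-1-en-2-yl}-6,6-(ethylenedioxy)-3-methylnon-2-enedioate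
Conditions: Me3SiOCH2CH2OSiMe3, Me3SiOTf (5 mol %), CH2Cl2, −78 → −20 °C; pyridine quench
Reagents that add atoms: 1,2-bis(trimethylsilyloxy)ethane, C[Si](C)(C)OCCO[Si](C)(C)C
Why: Noyori ketalisation runs aprotic and cold, so the β,γ-unsaturated ketone is masked as its dioxolane without enolisation, alkene migration or loss of the C7 configuration.

Step 10
Reactants: 16 1-tert-butyl 9-ethyl (2E,5S)-5-{3-[(tert-butyldiphenylsilyl)oxy]prop-1-en-2-yl}-6,6-(ethylenedioxy)-3-methylnon-2-enedioate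
Product: 17 tert-butyl (2E,5S)-5-{3-[(tert-butyldiphenylsilyl)oxy]prop-1-en-2-yl}-6,6-(ethylenedioxy)-9-[methoxy(methyl)amino]-3-methyl-9-oxonon-2-enoate
Conditions: MeNHOMe·HCl, i-PrMgCl, THF, −20 °C
Reagents that add atoms: N,O-dimethylhydroxylamine hydrochloride, CNOC.Cl
Why: Aminolysis of the unhindered ethyl ester by the magnesium amide (Weinreb amide synthesis) is chemoselective, the tert-butyl enoate being far too hindered to react.

Step 11
Reactants: 17 tert-butyl (2E,5S)-5-{3-[(tert-butyldiphenylsilyl)oxy]prop-1-en-2-yl}-6,6-(ethylenedioxy)-9-[methoxy(methyl)amino]-3-methyl-9-oxonon-2-enoate; 18 vinylmagnesium bromide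
Product: 19 tert-butyl (2E,5S)-5-{3-[(tert-butyldiphenylsilyl)oxy]prop-1-en-2-yl}-6,6-(ethylenedioxy)-3-methyl-9-oxoundeca-2,10-dienoate
Conditions: THF, −20 → 0 °C; inverse quench into cold 1 M HCl
Reagents that add atoms: none
Why: Weinreb ketone synthesis: the magnesium chelate stops after one addition, and the acidic inverse quench protonates the released amine before it can add to the vinyl ketone, which is used at once.

Step 12
Reactants: 19 tert-butyl (2E,5S)-5-{3-[(tert-butyldiphenylsilyl)oxy]prop-1-en-2-yl}-6,6-(ethylenedioxy)-3-methyl-9-oxoundeca-2,10-dienoate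
Product: 20 tert-butyl (2E,5S,8Z)-9-[(tert-butyldimethylsilyl)oxy]-5-{3-[(tert-butyldiphenylsilyl)oxy]prop-1-en-2-yl}-6,6-(ethylenedioxy)-3-methylundeca-2,8,10-trienoate
Conditions: t-BuMe2SiOTf, Et3N, CH2Cl2, −78 → 0 °C
Reagents that add atoms: tert-butyldimethylsilyl trifluoromethanesulfonate, CC(C)(C)[Si](C)(C)OS(=O)(=O)C(F)(F)F
Why: Soft enolisation of a vinyl ketone that has α-hydrogens only at C10 gives the 2-silyloxydiene regiospecifically, with the vinyl group trans to C9 (Z enol ether) to avoid allylic strain.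

Step 13
Reactants: 20 tert-butyl (2E,5S,8Z)-9-[(tert-butyldimethylsilyl)oxy]-5-{3-[(tert-butyldiphenylsilyl)oxy]prop-1-en-2-yl}-6,6-(ethylenedioxy)-3-methylundeca-2,8,10-trienoate
Product: 21 tert-butyl (4S,5S,7S,10S)-1-[(tert-butyldimethylsilyl)oxy]-13-[(tert-butyldiphenylsilyl)oxy]-8,8-(ethylenedioxy)eremophila-1,11-dien-15-oate (trans-fused; 10-H α, C14 and C15 β, C7 side chain α)
Conditions: toluene (5 mM), 2,6-di-tert-butyl-4-methylphenol (cat.), 170 °C, sealed base-washed tube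
Reagents that add atoms: none
Why: On heating, the electron-rich silyloxydiene C10=C1–C2=C3 and the electron-poor enoate C5=C4 combine in a concerted, asynchronous suprafacial [4+2] cycloaddition, the C3–C4 bond running ahead of the bond that creates quaternary C5. The closest known reaction type is the thermal intramolecular Diels–Alder reaction of 1,7,9-decatrienoates and of tethered 2-silyloxydienes to decalin enol ethers. Ring B closes through C5–C10 by folding of the four-atom tether C6–C9 into a chair, and ring A is the new cyclohexene finished by C3–C4. The (E)-enoate geometry fixes C4 against C5 (ester cis to C14), the endo arrangement with the tether anti to the ester fixes C10 (trans fusion), and the C7 substituent, equatorial on the chair tether, fixes the face of C5 so that C14 lies trans to it. The step needs regio-, endo- and facial selectivity: the tether and the single enolisable side of the vinyl ketone secure the first, the matched polarity of diene and dienophile the second, and the C7 stereocentre next to the C8 ketal the third; since C10 later becomes sp2, only the relation of C4 and C5 to C7 has to be carried on.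

Step 14
Reactants: 21 tert-butyl (4S,5S,7S,10S)-1-[(tert-butyldimethylsilyl)oxy]-13-[(tert-butyldiphenylsilyl)oxy]-8,8-(ethylenedioxy)eremophila-1,11-dien-15-oate
Product: 22 tert-butyl (4S,5S,7S,10S)-13-[(tert-butyldiphenylsilyl)oxy]-8,8-(ethylenedioxy)-1-oxoeremophil-11-en-15-oate
Conditions: Bu4NF, AcOH, THF, 0 °C
Reagents that add atoms: none
Why: Fluoride-induced cleavage of the silyl enol ether with buffered protonation at C2 frees the C1 ketone much faster than the primary TBDPS ether reacts and without enolisation towards C10.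

Step 15
Reactants: 22 tert-butyl (4S,5S,7S,10S)-13-[(tert-butyldiphenylsilyl)oxy]-8,8-(ethylenedioxy)-1-oxoeremophil-11-en-15-oate
Product: 23 tert-butyl (1R,4S,5S,7S,10S)-13-[(tert-butyldiphenylsilyl)oxy]-8,8-(ethylenedioxy)-1β-hydroxyeremophil-11-en-15-oate
Conditions: Li[HB(s-Bu)3], THF, −78 °C; aq. NH4Cl
Reagents that add atoms: none
Why: Selectride reduction: the bulky hydride attacks C1 along the equatorial α trajectory, away from the syn-axial C14 methyl, and should give the axial 1β-alcohol (1R) while C8 stays masked.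

Step 16
Reactants: 23 tert-butyl (1R,4S,5S,7S,10S)-13-[(tert-butyldiphenylsilyl)oxy]-8,8-(ethylenedioxy)-1β-hydroxyeremophil-11-en-15-oate
Product: 24 tert-butyl (1R,4S,5S,7S,10S)-13-[(tert-butyldiphenylsilyl)oxy]-1β-hydroxy-8-oxoeremophil-11-en-15-oate
Conditions: pyridinium p-toluenesulfonate, acetone/H2O (9:1), 55 °C
Reagents that add atoms: water, O
Why: Mild acid-catalysed ketal hydrolysis frees the C8 ketone; the equatorial C7 substituent is also the thermodynamic arrangement, and the tert-butyl ester and TBDPS ether tolerate this acid.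

Step 17
Reactants: 24 tert-butyl (1R,4S,5S,7S,10S)-13-[(tert-butyldiphenylsilyl)oxy]-1β-hydroxy-8-oxoeremophil-11-en-15-oate
Product: 27 tert-butyl (1R,4S,5R,7S)-13-[(tert-butyldiphenylsilyl)oxy]-1β-hydroxy-8-oxoeremophila-9,11-dien-15-oate, via O-silylated C8 silyl enol ether 25 (not isolated), via C1 silyl ether enone 26 (not isolated)
Conditions: Me3SiCl, LiN(i-Pr)2 (2.4 equiv), THF, −78 °C; then Pd(OAc)2, MeCN, rt; then 1 M HCl, THF, 0 °C
Reagents that add atoms: chlorotrimethylsilane, C[Si](C)(C)Cl (silicon is found in 25 and 26 only)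
Why: Kinetic deprotonation at the C9 methylene (the C1 lithium alkoxide, syn-axial to C9–H, holds the amide base nearby, whereas C7–H is tertiary and flanked by the large side chain) gives enol silane 25, and Saegusa–Ito oxidation (palladation at C9, β-hydride elimination of C10–H) installs C9=C10 before the C1 silyl ether is hydrolysed.

Step 18
Reactants: 6 (S)-4-benzyl-1,3-oxazolidin-2-one; 28 hexanoyl chloride
Product: 29 (S)-4-benzyl-3-hexanoyl-1,3-oxazolidin-2-one
Conditions: Et3N, 4-(dimethylamino)pyridine (cat.), CH2Cl2, 0 °C → rt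
Reagents that add atoms: none
Why: N-Acylation of the oxazolidinone through the acylpyridinium ion.

Step 19
Reactants: 29 (S)-4-benzyl-3-hexanoyl-1,3-oxazolidin-2-one
Product: 31 (S)-4-benzyl-3-[(S)-2-methylhexanoyl]-1,3-oxazolidin-2-one, via sodium Z-enolate 30 (not isolated)
Conditions: NaN(SiMe3)2, THF, −78 °C; then MeI
Reagents that add atoms: iodomethane, CI; sodium hexamethyldisilazide, C[Si](C)(C)[N-][Si](C)(C)C.[Na+] (sodium is found in 30 only)
Why: Evans alkylation: the chelated (Z)-enolate is methylated on the face opposite the benzyl group, which sets the side-chain stereocentre as S.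

Step 20
Reactants: 31 (S)-4-benzyl-3-[(S)-2-methylhexanoyl]-1,3-oxazolidin-2-one
Product: 32 (S)-2-methylhexan-1-ol
Conditions: LiBH4, MeOH (1 equiv), Et2O, 0 °C
Reagents that add atoms: none
Why: Reductive cleavage of the imide (hydride attack at the exocyclic carbonyl) releases the alcohol without touching the α-stereocentre and returns the auxiliary.

Step 21
Reactants: 32 (S)-2-methylhexan-1-ol; 33 ethyl 2-(triphenylphosphoranylidene)propanoate
Product: 35 ethyl (2E,4S)-2,4-dimethyloct-2-enoate, via (S)-2-methylhexanal 34 (not isolated)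
Conditions: PhI(OAc)2, TEMPO (10 mol %), CH2Cl2, rt; then 33, rt
Reagents that add atoms: none
Why: Oxoammonium (TEMPO) oxidation gives the α-branched aldehyde, which is trapped in the same flask by a Wittig reaction with the stabilised α-methyl ylide, expected to be E-selective, so the epimerisable aldehyde is never stored.

Step 22
Reactants: 35 ethyl (2E,4S)-2,4-dimethyloct-2-enoate
Product: 36 (2E,4S)-2,4-dimethyloct-2-enoic acid
Conditions: LiOH, THF/MeOH/H2O, 40 °C; then 1 M HCl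
Reagents that add atoms: lithium hydroxide, [Li+].[OH-] (supplies the hydroxyl oxygen)
Why: Saponification by acyl–oxygen cleavage; the γ-stereocentre is not acidic enough to be disturbed by hydroxide.

Step 23
Reactants: 27 tert-butyl (1R,4S,5R,7S)-13-[(tert-butyldiphenylsilyl)oxy]-1β-hydroxy-8-oxoeremophila-9,11-dien-15-oate; 36 (2E,4S)-2,4-dimethyloct-2-enoic acid
Product: 38 tert-butyl (1R,4S,5R,7S)-13-[(tert-butyldiphenylsilyl)oxy]-1β-{[(2E,4S)-2,4-dimethyloct-2-enoyl]oxy}-8-oxoeremophila-9,11-dien-15-oate, via Yamaguchi mixed anhydride 37 (not isolated)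
Conditions: 2,4,6-Cl3C6H2COCl, Et3N, THF, rt; then 27, 4-(dimethylamino)pyridine, toluene, rt → 40 °C
Reagents that add atoms: 2,4,6-trichlorobenzoyl chloride, O=C(Cl)c1c(Cl)cc(Cl)cc1Cl (found in 37 only)
Why: Yamaguchi esterification: the acylpyridinium ion formed from 37 acylates the allylic C1 alcohol with retention at C1, since only the O–acyl bond is made.

Step 24
Reactants: 38 tert-butyl (1R,4S,5R,7S)-13-[(tert-butyldiphenylsilyl)oxy]-1β-{[(2E,4S)-2,4-dimethyloct-2-enoyl]oxy}-8-oxoeremophila-9,11-dien-15-oate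
Product: 39 tert-butyl (1R,4S,5R,7S)-1β-{[(2E,4S)-2,4-dimethyloct-2-enoyl]oxy}-13-hydroxy-8-oxoeremophila-9,11-dien-15-oate
Conditions: HF·pyridine, pyridine, THF, 0 °C → rt
Reagents that add atoms: none
Why: Fluoride cleavage of the Si–O bond under buffered, non-basic conditions spares both esters and the base-sensitive C7 position.

Step 25
Reactants: 39 tert-butyl (1R,4S,5R,7S)-1β-{[(2E,4S)-2,4-dimethyloct-2-enoyl]oxy}-13-hydroxy-8-oxoeremophila-9,11-dien-15-oate
Product: 40 tert-butyl (1R,4S,5R,7S)-1β-{[(2E,4S)-2,4-dimethyloct-2-enoyl]oxy}-8,13-dioxoeremophila-9,11-dien-15-oate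
Conditions: MnO2, CH2Cl2, rt
Reagents that add atoms: none
Why: Allylic oxidation on MnO2 converts the only allylic alcohol into the 2-substituted acrolein under neutral conditions.

Step 26
Reactants: 40 tert-butyl (1R,4S,5R,7S)-1β-{[(2E,4S)-2,4-dimethyloct-2-enoyl]oxy}-8,13-dioxoeremophila-9,11-dien-15-oate
Product: 41 integric acid, (1R,4S,5R,7S)-1β-{[(2E,4S)-2,4-dimethyloct-2-enoyl]oxy}-8,13-dioxoeremophila-9,11-dien-15-oic acid
Conditions: CF3CO2H/CH2Cl2 (1:4), 0 °C
Reagents that add atoms: none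
Why: Acidolysis of the tert-butyl ester (E1-type loss of 2-methylpropene) frees the C15 acid without base, so the enal, the γ-acyloxy enone and C7 are not endangered.

**Compound list**

1 | hydroxyacetone | CC(=O)CO | starting material
2 | tert-butyl (triphenylphosphoranylidene)acetate | CC(C)(C)OC(=O)C=P(c1ccccc1)(c1ccccc1)c1ccccc1 | starting material
3 | tert-butyl (E)-4-hydroxy-3-methylbut-2-enoate | CC(C)(C)OC(=O)/C=C(\C)CO | intermediate
4 | tert-butyl (E)-4-[(tert-butyldiphenylsilyl)oxy]-3-methylbut-2-enoate | CC(C)(C)OC(=O)/C=C(\C)CO[Si](c1ccccc1)(c1ccccc1)C(C)(C)C | intermediate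
5 | (E)-4-[(tert-butyldiphenylsilyl)oxy]-3-methylbut-2-enoic acid | OC(=O)/C=C(\C)CO[Si](c1ccccc1)(c1ccccc1)C(C)(C)C | intermediate
6 | (S)-4-benzyl-1,3-oxazolidin-2-one | O=C1OC[C@H](Cc2ccccc2)N1 | starting material
7 | mixed anhydride of 5 with pivalic acid | CC(C)(C)C(=O)OC(=O)/C=C(\C)CO[Si](c1ccccc1)(c1ccccc1)C(C)(C)C | intermediate
8 | (S)-4-benzyl-3-{(E)-4-[(tert-butyldiphenylsilyl)oxy]-3-methylbut-2-enoyl}-1,3-oxazolidin-2-one | O=C1OC[C@H](Cc2ccccc2)N1C(=O)/C=C(\C)CO[Si](c1ccccc1)(c1ccccc1)C(C)(C)C | intermediate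
9 | tert-butyl (E)-4-bromo-3-methylbut-2-enoate | CC(C)(C)OC(=O)/C=C(\C)CBr | intermediate
10 | sodium (Z)-dienolate of 8 (ONa cis to C11, C11=C12 methylene) | [Na+].[O-]/C(=C\C(=C)CO[Si](c1ccccc1)(c1ccccc1)C(C)(C)C)N1C(=O)OC[C@@H]1Cc1ccccc1 | intermediate
11 | tert-butyl (2E,5S)-5-{[(4S)-4-benzyl-2-oxo-1,3-oxazolidin-3-yl]carbonyl}-6-{[(tert-butyldiphenylsilyl)oxy]methyl}-3-methylhepta-2,6-dienoate | CC(C)(C)OC(=O)/C=C(\C)C[C@H](C(=O)N1C(=O)OC[C@@H]1Cc1ccccc1)C(=C)CO[Si](c1ccccc1)(c1ccccc1)C(C)(C)C | intermediate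
12 | tert-butyl (2E,5S)-6-{[(tert-butyldiphenylsilyl)oxy]methyl}-5-[(ethylsulfanyl)carbonyl]-3-methylhepta-2,6-dienoate | CCSC(=O)[C@@H](C/C(C)=C/C(=O)OC(C)(C)C)C(=C)CO[Si](c1ccccc1)(c1ccccc1)C(C)(C)C | intermediate
13 | ethyl 3-iodopropanoate | CCOC(=O)CCI | starting material
14 | (3-ethoxy-3-oxopropyl)zinc iodide | CCOC(=O)CC[Zn]I | intermediate
15 | 1-tert-butyl 9-ethyl (2E,5S)-5-{3-[(tert-butyldiphenylsilyl)oxy]prop-1-en-2-yl}-3-methyl-6-oxonon-2-enedioate | CCOC(=O)CCC(=O)[C@@H](C/C(C)=C/C(=O)OC(C)(C)C)C(=C)CO[Si](c1ccccc1)(c1ccccc1)C(C)(C)C | intermediate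
16 | 1-tert-butyl 9-ethyl (2E,5S)-5-{3-[(tert-butyldiphenylsilyl)oxy]prop-1-en-2-yl}-6,6-(ethylenedioxy)-3-methylnon-2-enedioate | CCOC(=O)CCC1(OCCO1)[C@@H](C/C(C)=C/C(=O)OC(C)(C)C)C(=C)CO[Si](c1ccccc1)(c1ccccc1)C(C)(C)C | intermediate
17 | tert-butyl (2E,5S)-5-{3-[(tert-butyldiphenylsilyl)oxy]prop-1-en-2-yl}-6,6-(ethylenedioxy)-9-[methoxy(methyl)amino]-3-methyl-9-oxonon-2-enoate | CON(C)C(=O)CCC1(OCCO1)[C@@H](C/C(C)=C/C(=O)OC(C)(C)C)C(=C)CO[Si](c1ccccc1)(c1ccccc1)C(C)(C)C | intermediate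
18 | vinylmagnesium bromide | C=C[Mg]Br | starting material
19 | tert-butyl (2E,5S)-5-{3-[(tert-butyldiphenylsilyl)oxy]prop-1-en-2-yl}-6,6-(ethylenedioxy)-3-methyl-9-oxoundeca-2,10-dienoate | C=CC(=O)CCC1(OCCO1)[C@@H](C/C(C)=C/C(=O)OC(C)(C)C)C(=C)CO[Si](c1ccccc1)(c1ccccc1)C(C)(C)C | intermediate
20 | tert-butyl (2E,5S,8Z)-9-[(tert-butyldimethylsilyl)oxy]-5-{3-[(tert-butyldiphenylsilyl)oxy]prop-1-en-2-yl}-6,6-(ethylenedioxy)-3-methylundeca-2,8,10-trienoate | C=C/C(O[Si](C)(C)C(C)(C)C)=C/CC1(OCCO1)[C@@H](C/C(C)=C/C(=O)OC(C)(C)C)C(=C)CO[Si](c1ccccc1)(c1ccccc1)C(C)(C)C | intermediate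
21 | tert-butyl (4S,5S,7S,10S)-1-[(tert-butyldimethylsilyl)oxy]-13-[(tert-butyldiphenylsilyl)oxy]-8,8-(ethylenedioxy)eremophila-1,11-dien-15-oate | C=C(CO[Si](c1ccccc1)(c1ccccc1)C(C)(C)C)[C@@H]1C[C@@]2(C)[C@H](CC13OCCO3)C(O[Si](C)(C)C(C)(C)C)=CC[C@@H]2C(=O)OC(C)(C)C | intermediate
22 | tert-butyl (4S,5S,7S,10S)-13-[(tert-butyldiphenylsilyl)oxy]-8,8-(ethylenedioxy)-1-oxoeremophil-11-en-15-oate | C=C(CO[Si](c1ccccc1)(c1ccccc1)C(C)(C)C)[C@@H]1C[C@@]2(C)[C@H](CC13OCCO3)C(=O)CC[C@@H]2C(=O)OC(C)(C)C | intermediate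
23 | tert-butyl (1R,4S,5S,7S,10S)-13-[(tert-butyldiphenylsilyl)oxy]-8,8-(ethylenedioxy)-1β-hydroxyeremophil-11-en-15-oate | C=C(CO[Si](c1ccccc1)(c1ccccc1)C(C)(C)C)[C@@H]1C[C@@]2(C)[C@H](CC13OCCO3)[C@H](O)CC[C@@H]2C(=O)OC(C)(C)C | intermediate
24 | tert-butyl (1R,4S,5S,7S,10S)-13-[(tert-butyldiphenylsilyl)oxy]-1β-hydroxy-8-oxoeremophil-11-en-15-oate | C=C(CO[Si](c1ccccc1)(c1ccccc1)C(C)(C)C)[C@@H]1C[C@@]2(C)[C@H](CC1=O)[C@H](O)CC[C@@H]2C(=O)OC(C)(C)C | intermediate
25 | tert-butyl (1R,4S,5S,7S,10S)-13-[(tert-butyldiphenylsilyl)oxy]-1β,8-bis[(trimethylsilyl)oxy]eremophila-8,11-dien-15-oate | C=C(CO[Si](c1ccccc1)(c1ccccc1)C(C)(C)C)[C@@H]1C[C@@]2(C)[C@H](C=C1O[Si](C)(C)C)[C@H](O[Si](C)(C)C)CC[C@@H]2C(=O)OC(C)(C)C | intermediate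
26 | tert-butyl (1R,4S,5R,7S)-13-[(tert-butyldiphenylsilyl)oxy]-8-oxo-1β-[(trimethylsilyl)oxy]eremophila-9,11-dien-15-oate | C=C(CO[Si](c1ccccc1)(c1ccccc1)C(C)(C)C)[C@@H]1C[C@@]2(C)C(=CC1=O)[C@H](O[Si](C)(C)C)CC[C@@H]2C(=O)OC(C)(C)C | intermediate
27 | tert-butyl (1R,4S,5R,7S)-13-[(tert-butyldiphenylsilyl)oxy]-1β-hydroxy-8-oxoeremophila-9,11-dien-15-oate | C=C(CO[Si](c1ccccc1)(c1ccccc1)C(C)(C)C)[C@@H]1C[C@@]2(C)C(=CC1=O)[C@H](O)CC[C@@H]2C(=O)OC(C)(C)C | intermediate
28 | hexanoyl chloride | CCCCCC(=O)Cl | starting material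
29 | (S)-4-benzyl-3-hexanoyl-1,3-oxazolidin-2-one | CCCCCC(=O)N1C(=O)OC[C@@H]1Cc1ccccc1 | intermediate
30 | sodium (Z)-enolate of 29 | [Na+].CCCC/C=C(\[O-])N1C(=O)OC[C@@H]1Cc1ccccc1 | intermediate
31 | (S)-4-benzyl-3-[(S)-2-methylhexanoyl]-1,3-oxazolidin-2-one | CCCC[C@H](C)C(=O)N1C(=O)OC[C@@H]1Cc1ccccc1 | intermediate
32 | (S)-2-methylhexan-1-ol | CCCC[C@H](C)CO | intermediate
33 | ethyl 2-(triphenylphosphoranylidene)propanoate | CCOC(=O)C(C)=P(c1ccccc1)(c1ccccc1)c1ccccc1 | starting material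
34 | (S)-2-methylhexanal | CCCC[C@H](C)C=O | intermediate
35 | ethyl (2E,4S)-2,4-dimethyloct-2-enoate | CCCC[C@H](C)/C=C(\C)C(=O)OCC | intermediate
36 | (2E,4S)-2,4-dimethyloct-2-enoic acid | CCCC[C@H](C)/C=C(\C)C(=O)O | intermediate
37 | mixed anhydride of 36 with 2,4,6-trichlorobenzoic acid | CCCC[C@H](C)/C=C(\C)C(=O)OC(=O)c1c(Cl)cc(Cl)cc1Cl | intermediate
38 | tert-butyl (1R,4S,5R,7S)-13-[(tert-butyldiphenylsilyl)oxy]-1β-{[(2E,4S)-2,4-dimethyloct-2-enoyl]oxy}-8-oxoeremophila-9,11-dien-15-oate | C=C(CO[Si](c1ccccc1)(c1ccccc1)C(C)(C)C)[C@@H]1C[C@@]2(C)C(=CC1=O)[C@H](OC(=O)/C(C)=C/[C@@H](C)CCCC)CC[C@@H]2C(=O)OC(C)(C)C | intermediate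
39 | tert-butyl (1R,4S,5R,7S)-1β-{[(2E,4S)-2,4-dimethyloct-2-enoyl]oxy}-13-hydroxy-8-oxoeremophila-9,11-dien-15-oate | C=C(CO)[C@@H]1C[C@@]2(C)C(=CC1=O)[C@H](OC(=O)/C(C)=C/[C@@H](C)CCCC)CC[C@@H]2C(=O)OC(C)(C)C | intermediate
40 | tert-butyl (1R,4S,5R,7S)-1β-{[(2E,4S)-2,4-dimethyloct-2-enoyl]oxy}-8,13-dioxoeremophila-9,11-dien-15-oate | C=C(C=O)[C@@H]1C[C@@]2(C)C(=CC1=O)[C@H](OC(=O)/C(C)=C/[C@@H](C)CCCC)CC[C@@H]2C(=O)OC(C)(C)C | intermediate
41 | integric acid | C=C(C=O)[C@@H]1C[C@@]2(C)C(=CC1=O)[C@H](OC(=O)/C(C)=C/[C@@H](C)CCCC)CC[C@@H]2C(=O)O | target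

**Step count.** Total: 26 steps. Longest linear sequence: 20 steps (1–4, 6–17, 23–26); step 5 and steps 18–22 are side branches.

**Steps most likely to fail**

Step 13. The cycloaddition onto the β,β-disubstituted enoate may be too slow at a temperature that the tert-butyl ester and the silyl enol ether tolerate. The exo (cis-fused) or wrong-face pathway may compete, and the diene may add to the C11=C12 alkene across the shorter tether. The fallback raises dienophile reactivity by moving C15 to the aldehyde level. It sets out from 20: i-Bu2AlH (CH2Cl2, −78 °C) should reduce only the tert-butyl enoate to the (E)-allylic alcohol F1, and MnO2 should give the (E)-enal F2. F2 is expected to cyclise near 100 °C in toluene through the same chair-tether transition state to the aldehyde adduct F3. Bu4NF/AcOH then gives the keto aldehyde F4, and Pinnick oxidation (NaClO2, NaH2PO4, 2-methylbut-2-ene) gives the keto acid F5. tert-Butyl 2,2,2-trichloroacetimidate (cat. BF3·OEt2) restores the ester, and the route is rejoined at 22.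

Step 17. Deprotonation may take place at the allylic, thermodynamically more acidic C7–H instead of C9, leading after silylation and palladation to the wrong unsaturation. The fallback obtains the regiochemistry from an enamine instead of a kinetic enolate. It sets out from 24: pyrrolidine (cat. TsOH, benzene, removal of water) should give the less substituted pyrrolidine enamine F6, because allylic strain disfavours the enamine towards substituted C7. PhSeCl followed by aqueous work-up should give the 9-phenylselanyl ketone F7. H2O2/pyridine converts it into the selenoxide F8, whose syn-elimination can only run towards C10–H, and the route is rejoined at 27.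

Step 23. Acylation of the hindered pseudo-axial allylic alcohol next to C14 by an α-methyl enoyl donor may stall. The activated acid may also lose its C4′ configuration by γ-deprotonation to a vinylketene. The fallback builds the side chain on the core. It sets out from 27: 2-(diethoxyphosphoryl)propanoic acid (N,N′-dicyclohexylcarbodiimide, 4-(dimethylamino)pyridine) should give the phosphonate ester F9. A Horner–Wadsworth–Emmons reaction of F9 with aldehyde 34 (made from 32 as in step 21 without the ylide) under LiCl/i-Pr2NEt in MeCN should form the (E)-enoate, and the route is rejoined at 38.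

**Further compounds**

F1 | step 13 | (2E,5S,8Z)-9-[(tert-butyldimethylsilyl)oxy]-5-{3-[(tert-butyldiphenylsilyl)oxy]prop-1-en-2-yl}-6,6-(ethylenedioxy)-3-methylundeca-2,8,10-trien-1-ol | C=C/C(O[Si](C)(C)C(C)(C)C)=C/CC1(OCCO1)[C@@H](C/C(C)=C/CO)C(=C)CO[Si](c1ccccc1)(c1ccccc1)C(C)(C)C
F2 | step 13 | (2E,5S,8Z)-9-[(tert-butyldimethylsilyl)oxy]-5-{3-[(tert-butyldiphenylsilyl)oxy]prop-1-en-2-yl}-6,6-(ethylenedioxy)-3-methylundeca-2,8,10-trienal | C=C/C(O[Si](C)(C)C(C)(C)C)=C/CC1(OCCO1)[C@@H](C/C(C)=C/C=O)C(=C)CO[Si](c1ccccc1)(c1ccccc1)C(C)(C)C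
F3 | step 13 | (4S,5S,7S,10S)-1-[(tert-butyldimethylsilyl)oxy]-13-[(tert-butyldiphenylsilyl)oxy]-8,8-(ethylenedioxy)eremophila-1,11-dien-15-al | C=C(CO[Si](c1ccccc1)(c1ccccc1)C(C)(C)C)[C@@H]1C[C@@]2(C)[C@H](CC13OCCO3)C(O[Si](C)(C)C(C)(C)C)=CC[C@@H]2C=O
F4 | step 13 | (4S,5R,7S,10S)-13-[(tert-butyldiphenylsilyl)oxy]-8,8-(ethylenedioxy)-1-oxoeremophil-11-en-15-al | C=C(CO[Si](c1ccccc1)(c1ccccc1)C(C)(C)C)[C@@H]1C[C@@]2(C)[C@H](CC13OCCO3)C(=O)CC[C@@H]2C=O
F5 | step 13 | (4S,5S,7S,10S)-13-[(tert-butyldiphenylsilyl)oxy]-8,8-(ethylenedioxy)-1-oxoeremophil-11-en-15-oic acid | C=C(CO[Si](c1ccccc1)(c1ccccc1)C(C)(C)C)[C@@H]1C[C@@]2(C)[C@H](CC13OCCO3)C(=O)CC[C@@H]2C(=O)O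
F6 | step 17 | pyrrolidine enamine of 24 with the C8=C9 double bond | C=C(CO[Si](c1ccccc1)(c1ccccc1)C(C)(C)C)[C@@H]1C[C@@]2(C)[C@H](C=C1N3CCCC3)[C@H](O)CC[C@@H]2C(=O)OC(C)(C)C
F7 | step 17 | 9-(phenylselanyl) derivative of 24 (C9 epimers) | C=C(CO[Si](c1ccccc1)(c1ccccc1)C(C)(C)C)[C@@H]1C[C@@]2(C)[C@H](C([Se]c3ccccc3)C1=O)[C@H](O)CC[C@@H]2C(=O)OC(C)(C)C
F8 | step 17 | selenoxide of F7 | C=C(CO[Si](c1ccccc1)(c1ccccc1)C(C)(C)C)[C@@H]1C[C@@]2(C)[C@H](C([Se](=O)c3ccccc3)C1=O)[C@H](O)CC[C@@H]2C(=O)OC(C)(C)C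
F9 | step 23 | tert-butyl (1R,4S,5R,7S)-13-[(tert-butyldiphenylsilyl)oxy]-1β-{[2-(diethoxyphosphoryl)propanoyl]oxy}-8-oxoeremophila-9,11-dien-15-oate | C=C(CO[Si](c1ccccc1)(c1ccccc1)C(C)(C)C)[C@@H]1C[C@@]2(C)C(=CC1=O)[C@H](OC(=O)C(C)P(=O)(OCC)OCC)CC[C@@H]2C(=O)OC(C)(C)C
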